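## Retrosynthetic overview

1. Target ⇒ 3'-O-benzyl-5-O-methyl flavone: the end game is chelation-controlled 5-O-demethylation, then hydrogenolysis of the benzyl ether.
2. Ring C (pyranone) ⇒ 2'-hydroxychalcone by oxidative cyclisation (I2/DMSO); it is the only ring formed, both benzene rings are bought.
3. Chalcone Cα–Cβ ⇒ intermolecular Claisen–Schmidt aldol condensation of an A-ring acetophenone with a B-ring benzaldehyde (key C–C bond).
4. A-ring ketone ⇒ 1,2,3,5-tetramethoxybenzene ⇒ 3,4,5-trimethoxyphenol (O-methylation, then Friedel–Crafts acetylation with ortho-demethylation).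
5. B-ring aldehyde ⇒ 3-hydroxy-4,5-dimethoxybenzaldehyde (O-benzylation).

Assumption: the target is achiral (no stereocentre), so there is no enantiomer to control; the only stereo-element on the route is the E alkene of chalcone 8, and the racemic centres of the transient intermediates 7 and 9 disappear in the same flask.

## Route

Step 1
Reactants: 1 3,4,5-trimethoxyphenol
Product: 2 1,2,3,5-tetramethoxybenzene
Conditions: MeI (1.5 equiv), K2CO3 (2 equiv), acetone, reflux, 12 h
Reagents that add atoms: iodomethane, CI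
Why: Williamson O-methylation of the phenoxide, which is the only nucleophilic site in 1.

Step 2
Reactants: 2 1,2,3,5-tetramethoxybenzene
Product: 4 1-(2-hydroxy-3,4,6-trimethoxyphenyl)ethanone, via 2,3,4,6-tetramethoxyacetophenone 3 (not isolated)
Conditions: AcCl (1.2 equiv), AlCl3 (2.5 equiv), Et2O, 0 °C → rt, 24 h; then ice/aq. HCl
Reagents that add atoms: acetyl chloride, CC(=O)Cl
Why: Friedel–Crafts acylation can only occur at the two symmetry-equivalent free positions of 2, and the AlCl3 bound to the new carbonyl then cleaves the ortho-methoxy group that is twisted out of plane by its 3-OMe neighbour (chelation-controlled ortho-demethylation), the resulting aluminium chelate shielding the other ortho-OMe.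

Step 3
Reactants: 5 3-hydroxy-4,5-dimethoxybenzaldehyde
Product: 6 3-(benzyloxy)-4,5-dimethoxybenzaldehyde
Conditions: BnBr (1.2 equiv), K2CO3 (2 equiv), DMF, 60 °C
Reagents that add atoms: benzyl bromide, BrCc1ccccc1
Why: Williamson O-benzylation of the single phenol gives an ether that tolerates the strongly basic aldol step and the hot I2/DMSO step.

Step 4
Reactants: 4 1-(2-hydroxy-3,4,6-trimethoxyphenyl)ethanone; 6 3-(benzyloxy)-4,5-dimethoxybenzaldehyde
Product: 8 (E)-3-[3-(benzyloxy)-4,5-dimethoxyphenyl]-1-(2-hydroxy-3,4,6-trimethoxyphenyl)prop-2-en-1-one, via racemic aldol adduct 7 (not isolated)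
Conditions: KOH (50% aq.), EtOH, rt, 36–48 h; then dil. HCl, 0 °C
Reagents that add atoms: none
Why: Claisen–Schmidt crossed aldol condensation in which only the ketone can enolise and only the aldehyde is electrophilic, followed by E1cB dehydration that erases the carbinol stereocentre of 7 and gives the conjugated E alkene under thermodynamic control.

Step 5
Reactants: 8 (E)-3-[3-(benzyloxy)-4,5-dimethoxyphenyl]-1-(2-hydroxy-3,4,6-trimethoxyphenyl)prop-2-en-1-one
Product: 10 2-[3-(benzyloxy)-4,5-dimethoxyphenyl]-5,7,8-trimethoxy-4H-chromen-4-one, via racemic flavanone 9 (not isolated)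
Conditions: I2 (10 mol%), DMSO, 130 °C, 2 h; aq. Na2S2O3 work-up
Reagents that add atoms: none
Why: Oxidative cyclisation of a 2'-hydroxychalcone by 6-endo oxa-Michael closure of the free 2'-phenol, then iodine-mediated dehydrogenation (α-iodination and loss of HI) with DMSO re-oxidising HI to I2, so the C2 centre of 9 becomes sp2.

Step 6
Reactants: 10 2-[3-(benzyloxy)-4,5-dimethoxyphenyl]-5,7,8-trimethoxy-4H-chromen-4-one
Product: 11 2-[3-(benzyloxy)-4,5-dimethoxyphenyl]-5-hydroxy-7,8-dimethoxy-4H-chromen-4-one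
Conditions: anhydrous AlCl3 (6 equiv), MeCN, rt → 50 °C; then 2% aq. HCl, 60 °C, 20 min
Reagents that add atoms: none
Why: Chelation-controlled Lewis-acid demethylation, in which only the 5-OMe peri to the C4 carbonyl can form the six-membered aluminium chelate, while the acetonitrile-tempered AlCl3 leaves the other four methyl ethers and the benzyl ether intact.

Step 7
Reactants: 11 2-[3-(benzyloxy)-4,5-dimethoxyphenyl]-5-hydroxy-7,8-dimethoxy-4H-chromen-4-one
Product: 12 5-hydroxy-2-(3-hydroxy-4,5-dimethoxyphenyl)-7,8-dimethoxy-4H-chromen-4-one (5,3'-dihydroxy-7,8,4',5'-tetramethoxyflavone)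
Conditions: H2 (1 atm), 10% Pd/C, EtOAc–MeOH, rt
Reagents that add atoms: none
Why: Catalytic hydrogenolysis of the benzylic C–O bond is neutral, so no Wessely–Moser scrambling of the 5-hydroxy-7,8-dimethoxy ring can occur, and the vinylogous-ester C2=C3 bond of the flavone is not reduced at 1 atm and room temperature.

## Compound list

1 | 3,4,5-trimethoxyphenol | COc1cc(O)cc(OC)c1OC | starting material
2 | 1,2,3,5-tetramethoxybenzene | COc1cc(OC)c(OC)c(OC)c1 | intermediate
3 | 1-(2,3,4,6-tetramethoxyphenyl)ethanone (2,3,4,6-tetramethoxyacetophenone) | CC(=O)c1c(OC)cc(OC)c(OC)c1OC | intermediate (not isolated)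
4 | 1-(2-hydroxy-3,4,6-trimethoxyphenyl)ethanone | CC(=O)c1c(O)c(OC)c(OC)cc1OC | intermediate
5 | 3-hydroxy-4,5-dimethoxybenzaldehyde | COc1cc(C=O)cc(O)c1OC | starting material
6 | 3-(benzyloxy)-4,5-dimethoxybenzaldehyde | COc1cc(C=O)cc(OCc2ccccc2)c1OC | intermediate
7 | 3-[3-(benzyloxy)-4,5-dimethoxyphenyl]-3-hydroxy-1-(2-hydroxy-3,4,6-trimethoxyphenyl)propan-1-one, racemic | COc1cc(C(O)CC(=O)c2c(O)c(OC)c(OC)cc2OC)cc(OCc2ccccc2)c1OC | intermediate (not isolated)
8 | (E)-3-[3-(benzyloxy)-4,5-dimethoxyphenyl]-1-(2-hydroxy-3,4,6-trimethoxyphenyl)prop-2-en-1-one | COc1cc(/C=C/C(=O)c2c(O)c(OC)c(OC)cc2OC)cc(OCc2ccccc2)c1OC | intermediate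
9 | 2-[3-(benzyloxy)-4,5-dimethoxyphenyl]-5,7,8-trimethoxychroman-4-one, racemic | COc1cc(C2CC(=O)c3c(OC)cc(OC)c(OC)c3O2)cc(OCc2ccccc2)c1OC | intermediate (not isolated)
10 | 2-[3-(benzyloxy)-4,5-dimethoxyphenyl]-5,7,8-trimethoxy-4H-chromen-4-one | COc1cc(-c2cc(=O)c3c(OC)cc(OC)c(OC)c3o2)cc(OCc2ccccc2)c1OC | intermediate
11 | 2-[3-(benzyloxy)-4,5-dimethoxyphenyl]-5-hydroxy-7,8-dimethoxy-4H-chromen-4-one | COc1cc(-c2cc(=O)c3c(O)cc(OC)c(OC)c3o2)cc(OCc2ccccc2)c1OC | intermediate
12 | 5-hydroxy-2-(3-hydroxy-4,5-dimethoxyphenyl)-7,8-dimethoxy-4H-chromen-4-one | COc1cc(-c2cc(=O)c3c(O)cc(OC)c(OC)c3o2)cc(O)c1OC | target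

## Step count and risks

Total step count: 7 (steps 1–2 build the A-ring ketone, step 3 the B-ring aldehyde, steps 4–7 are the common sequence).
Longest linear sequence: 6 steps (1 → 2 → 4 → 8 → 10 → 11 → 12).

The three steps most likely to fail:

Step 2. The risk is that AlCl3 cleaves the wrong ortho-methoxy group (giving the 6-hydroxy-2,3,4-trimethoxy isomer) or both, so that the ring-oxygen position is not secured. The fallback sets out from 6 and comes back at 4, and fixes the free hydroxyl by a benzyl ether instead of by a choice between two methoxy groups. Baeyer–Villiger oxidation of 6 (mCPBA, CH2Cl2) gives 3-(benzyloxy)-4,5-dimethoxyphenyl formate F1, which is saponified (KOH, MeOH–H2O) to 3-(benzyloxy)-4,5-dimethoxyphenol F2. Methylation (MeI, K2CO3, acetone) gives 1-(benzyloxy)-2,3,5-trimethoxybenzene F3, and hydrogenolysis (H2, Pd/C) gives 2,3,5-trimethoxyphenol F4. Acetylation of this free phenol with AcOH/BF3·OEt2 at 85 °C goes ortho to the hydroxyl through the BF2 chelate and delivers 4; any para-acylated isomer is not chelated and is removed by base extraction.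

Step 5. The risks are iodination of the very electron-rich A ring at C6 or HI-induced ether cleavage at 130 °C. The fallback sets out from 8 and comes back at 10, and separates ring closure from oxidation. Chalcone 8 is cyclised on purpose to flavanone 9 (NaOAc, EtOH, reflux), which is isolated and then dehydrogenated with DDQ in dioxane at reflux, with no iodine or HI present. This detour makes no compound outside the list (none F0).

Step 6. The risks are partial loss of the benzyl ether under AlCl3, followed by phenol-assisted cleavage of the neighbouring 4'-OMe, or attack on the 8-OMe. The fallback sets out from 10 and comes back at 12, and changes the protecting-group logic so that no benzyl ether and no free ortho-phenol meets the Lewis acid. Hydrogenolysis of 10 (H2, Pd/C) gives 3'-hydroxy-5,7,8,4',5'-pentamethoxyflavone F5, and acetylation (Ac2O, pyridine) gives 3'-acetoxy-5,7,8,4',5'-pentamethoxyflavone F6. BCl3 (CH2Cl2, −78 → 0 °C) then removes only the chelating 5-O-methyl group to give 3'-acetoxy-5-hydroxy-7,8,4',5'-tetramethoxyflavone F7, and mild methanolysis (K2CO3, MeOH, rt) releases 12.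

## Further compounds

F1 | step 2 | 3-(benzyloxy)-4,5-dimethoxyphenyl formate | O=COc1cc(OC)c(OC)c(OCc2ccccc2)c1
F2 | step 2 | 3-(benzyloxy)-4,5-dimethoxyphenol | Oc1cc(OC)c(OC)c(OCc2ccccc2)c1
F3 | step 2 | 1-(benzyloxy)-2,3,5-trimethoxybenzene | COc1cc(OC)c(OC)c(OCc2ccccc2)c1
F4 | step 2 | 2,3,5-trimethoxyphenol | COc1cc(OC)c(OC)c(O)c1
F0 | step 5 | none | none
F5 | step 6 | 3'-hydroxy-5,7,8,4',5'-pentamethoxyflavone | COc1cc(-c2cc(=O)c3c(OC)cc(OC)c(OC)c3o2)cc(O)c1OC
F6 | step 6 | 3'-acetoxy-5,7,8,4',5'-pentamethoxyflavone | COc1cc(-c2cc(=O)c3c(OC)cc(OC)c(OC)c3o2)cc(OC(C)=O)c1OC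
F7 | step 6 | 3'-acetoxy-5-hydroxy-7,8,4',5'-tetramethoxyflavone | COc1cc(-c2cc(=O)c3c(O)cc(OC)c(OC)c3o2)cc(OC(C)=O)c1OC
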